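## Plan

- **Cuts (retrosynthesis):** C2–OH back to a C2 ketone; C7–OAc/C8–Me back to a C7=C8 alkene and then a C8 ketone; ring C opened at C1–C16 (with C10–H); C9–C11; ring B opened at C9=C10 (aldol); finally both lactone bonds, C19–C5 and C18–C4, together, leaving a monocyclic 2-bromocyclohexenol whose C3 oxygen becomes the lactone oxygen.
- **Forward order:** ring A (commercial cyclohexenone monoketal plus the C6–C9/C20 chain) → lactone and quaternary C5 in one flask → ring B by aldol condensation → quaternary C9 by alkylation with the bromofuroylmethyl unit → ring C by reductive Heck closure → C17 and C7–OAc → C2–OH.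
- **Enabling feature:** C19 (OCH2) sits on quaternary C5 next to a C3=C4 double bond whose C4 carries the lactone carbonyl C18. That is the product pattern of an allylic transposition: a C3–O–CH2Li ether of a C4(Br)=C5 alkene can shift OCH2 to C5, move the alkene to C3=C4 and keep Br on C4 for lithiation and CO2 capture, with the freed alkoxide placed to close the five-membered lactone.
- **Stereochemistry:** one CBS reduction (C3) is relayed to C5 by the [2,3] shift; C9 is alkylated anti to C19; C1 and C10 come from syn furyl/H delivery from the face of the C9 tether; C7/C8 from syn hydroboration anti to the axial C19 and C20; C2 from axial hydride attack on a ketone.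

Key step: step 6

Numbering used in the text (on the target): ring A = C1 (furyl), C2 (OH), C3=C4, C5 (quaternary), C10; ring B = C5, C6, C7 (OAc), C8 (methyl C17), C9 (methyl C20 and C11), C10; ring C = C1, C10, C9, C11, C12 (C=O), furan C13 and C16; lactone = C18 (C=O, on C4) and C19 (CH2, on C5). "Top" is the face of C19.

Remark: compounds 26 to 35 are carried as mixtures of C2 epimers (SMILES without a C2 descriptor); both epimers converge at ketone 36.

## Route

Step 1
Reactants: 1 pent-1-en-3-one
Product: 3 2-(2-bromoethyl)-2-ethyl-1,3-dioxolane, via 1-bromopentan-3-one 2 (not isolated)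
Conditions: HBr (g), CH2Cl2, 0 °C; then HOCH2CH2OH, TsOH (cat.), benzene, reflux (Dean–Stark)
Reagents that add atoms: hydrogen bromide Br; ethane-1,2-diol OCCO
Why: Conjugate hydrobromination of the enone followed by acid-catalysed ketalisation with azeotropic water removal is the standard route to β-bromo ketals and should give the masked 3-oxopentyl donor without forming a stereocentre.

Step 2
Reactants: 3 2-(2-bromoethyl)-2-ethyl-1,3-dioxolane; 4 1,4-dioxaspiro[4.5]dec-6-en-8-one
Product: 7 6-[2-(2-ethyl-1,3-dioxolan-2-yl)ethyl]-1,4-dioxaspiro[4.5]dec-6-en-8-one, via Grignard reagent 5 (not isolated), via silyl enol ether 6 (not isolated)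
Conditions: Mg, THF, 20 °C; then 4, CuBr·SMe2 (10 mol%), Me3SiCl, THF, −78 °C; then Pd(OAc)2 (1.05 equiv), MeCN, rt
Reagents that add atoms: none
Why: Copper-catalysed conjugate addition of the Grignard reagent in the presence of Me3SiCl should trap the regiodefined enolate as silyl enol ether 6, and Saegusa–Ito oxidation should restore the enone with the side chain on C5, erasing the transient C5 stereocentre.

Step 3
Reactants: 7 6-[2-(2-ethyl-1,3-dioxolan-2-yl)ethyl]-1,4-dioxaspiro[4.5]dec-6-en-8-one
Product: 9 7-bromo-6-[2-(2-ethyl-1,3-dioxolan-2-yl)ethyl]-1,4-dioxaspiro[4.5]dec-6-en-8-one, via dibromide 8 (not isolated)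
Conditions: Br2 (1.05 equiv), CH2Cl2, 0 °C; then Et3N (1.6 equiv), 0 °C → rt
Reagents that add atoms: bromine BrBr
Why: Bromine addition across the enone double bond and loss of HBr on adding Et3N is the standard α-bromination of β-substituted cyclohexenones and should place the halogen on C4, where the lactone carbonyl is attached later, without forming a stereocentre.

Step 4
Reactants: 9 7-bromo-6-[2-(2-ethyl-1,3-dioxolan-2-yl)ethyl]-1,4-dioxaspiro[4.5]dec-6-en-8-one
Product: 10 (8R)-7-bromo-6-[2-(2-ethyl-1,3-dioxolan-2-yl)ethyl]-1,4-dioxaspiro[4.5]dec-6-en-8-ol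
Conditions: (S)-1-methyl-3,3-diphenyltetrahydro-1H,3H-pyrrolo[1,2-c][1,3,2]oxazaborole (20 mol%), catecholborane (1.5 equiv), toluene, −78 °C
Reagents that add atoms: none
Why: In this Corey–Bakshi–Shibata reduction the α-bromovinyl group should act as the large substituent (as with 2-bromocyclohexenone), so hydride is delivered to one face of the achiral ketone and the C3 carbinol should be set as R, the only externally controlled stereocentre of the route.

Step 5
Reactants: 10 (8R)-7-bromo-6-[2-(2-ethyl-1,3-dioxolan-2-yl)ethyl]-1,4-dioxaspiro[4.5]dec-6-en-8-ol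
Product: 11 (8R)-7-bromo-6-[2-(2-ethyl-1,3-dioxolan-2-yl)ethyl]-8-[(tributylstannyl)methoxy]-1,4-dioxaspiro[4.5]dec-6-ene
Conditions: KH, 18-crown-6 (cat.), Bu3SnCH2I, THF, 0 °C → rt
Reagents that add atoms: tributyl(iodomethyl)stannane CCCC[Sn](CCCC)(CCCC)CI
Why: Williamson etherification of the potassium alkoxide with the iodomethylstannane should give the rearrangement precursor without touching the C3 stereocentre.

Step 6
Reactants: 11 (8R)-7-bromo-6-[2-(2-ethyl-1,3-dioxolan-2-yl)ethyl]-8-[(tributylstannyl)methoxy]-1,4-dioxaspiro[4.5]dec-6-ene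
Product: 16 (3aS)-3a-[2-(2-ethyl-1,3-dioxolan-2-yl)ethyl]-5,6-dihydro-3H-spiro[2-benzofuran-4,2'-[1,3]dioxolan]-1(3aH)-one, via lithiomethyl ether 12 (not isolated), via bromo alkoxide 13 (not isolated), via vinyllithium 14 (not isolated), via hydroxy acid 15 (not isolated)
Conditions: MeLi (1.1 equiv), THF, −78 → −40 °C; then t-BuLi (2.2 equiv), −78 °C; then CO2 (g), −78 → 0 °C; then 1 M HCl (to pH 3), 0 °C → rt
Reagents that add atoms: carbon dioxide O=C=O
Why: Tin–lithium exchange with MeLi should give α-alkoxymethyllithium 12, whose carbanion adds suprafacially to C5 through a five-membered envelope transition state while the C3–O bond breaks ([2,3]-sigmatropic Wittig–Still rearrangement), so that C19–C5 forms on the face that carried the C3 oxygen, the double bond moves to C3=C4 and bromine stays on C4; t-BuLi then turns bromoalkene 13 into vinyllithium 14, CO2 forms C18–C4 and acid closes the lactone. The closest known reaction types are the Still [2,3]-Wittig rearrangement of stannylmethyl allyl ethers used to build hydroxymethyl-bearing quaternary carbons and the bromine–lithium exchange and carboxylation of alkenyl bromides, run here in one flask because the first event creates the substrate of the second. The single ring closed is the γ-lactone (C5, C19, O, C18, C4), by 5-exo-trig acyl substitution of hydroxy acid 15. The single new stereocentre, quaternary C5, is controlled by the R carbinol at C3 from step 4, whose chirality is transferred across the allyl unit as C3 becomes sp2. The step needs the [2,3] shift to beat the [1,2] shift and tin–lithium exchange to precede bromine–lithium exchange: a pseudo-axial C3–O bond in the cyclohexene half-chair lies parallel to the alkene π system for the concerted path, and the α-alkoxystannane should exchange with MeLi at −78 °C far faster than the hindered vinyl bromide. The two ketals carry both future ketone carbons through the organolithium stages.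

Step 7
Reactants: 16 (3aS)-3a-[2-(2-ethyl-1,3-dioxolan-2-yl)ethyl]-5,6-dihydro-3H-spiro[2-benzofuran-4,2'-[1,3]dioxolan]-1(3aH)-one
Product: 18 tricyclic enone lactone (rings A and B plus lactone; C8 ketone conjugated to C9=C10; C20 methyl on C9), via diketone 17 (not isolated)
Conditions: 2 M HCl, THF, 40 °C; then TsOH·H2O (20 mol%), toluene, reflux (Dean–Stark)
Reagents that add atoms: water O
Why: Acid hydrolysis should unmask both ketones, and acid-catalysed intramolecular aldol condensation (Robinson-type closure of the six-membered ring B by attack of C9 on the C10 ketone, then dehydration) should give the C9=C10 enone, the reversible bridged ketol from C1 attack being drained by the irreversible dehydration, with no new stereocentre.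

Step 8
Reactants: 19 2-bromofuran-3-carboxylic acid
Product: 22 2-bromo-1-(2-bromofuran-3-yl)ethan-1-one, via acid chloride 20 (not isolated), via diazoketone 21 (not isolated)
Conditions: (COCl)2, DMF (cat.), CH2Cl2, rt; then CH2N2 (3 equiv), Et2O, 0 °C; then 48% aq. HBr, 0 °C
Reagents that add atoms: diazomethane C=[N+]=[N-]; hydrogen bromide Br
Why: In this Arndt–Eistert-type sequence the acid chloride should acylate diazomethane and HBr should convert the α-diazoketone into the bromomethyl ketone, with no stereocentre involved.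

Step 9
Reactants: 18 tricyclic enone lactone; 22 2-bromo-1-(2-bromofuran-3-yl)ethan-1-one
Product: 24 C9-alkylated diketone (C9 quaternary with C20 on top and C11 below; C8 ketone; skipped diene C10=C1 and C3=C4), via potassium dienolate 23 (not isolated)
Conditions: KOtBu (1.1 equiv), t-BuOH–THF, 0 °C; then 22, THF, −78 → 0 °C
Reagents that add atoms: none
Why: Thermodynamic γ-deprotonation at C1 should give heteroannular dienolate 23, whose α-carbon C9 is alkylated by the phenacyl-type bromide with deconjugation to C10=C1 (deconjugative α-alkylation of a Wieland–Miescher-type enone), the electrophile entering on the bottom face anti to the pseudo-axial C19 so that C20 ends cis to C19.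

Step 10
Reactants: 24 C9-alkylated diketone
Product: 25 cross-conjugated dienone (C2 ketone between C10=C1 and C3=C4)
Conditions: CrO3 (10 mol%), t-BuOOH (70% aq., 6 equiv), CH2Cl2, rt
Reagents that add atoms: tert-butyl hydroperoxide CC(C)(C)OO
Why: Chromium-catalysed allylic oxidation with t-BuOOH should select the doubly allylic C2 methylene, which has the weakest C–H bonds, and convert the 1,4-diene into the 2,5-cyclohexadienone as in the oxidation of Birch-type 1,4-dienes, with no stereocentre formed.

Step 11
Reactants: 25 cross-conjugated dienone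
Product: 27 C2 tert-butyldimethylsilyl ether (C2 epimer mixture), via bis-allylic alcohol 26 (not isolated)
Conditions: NaBH4 (1 equiv), CeCl3·7H2O, MeOH, −78 °C; aqueous work-up; then t-BuMe2SiCl, imidazole, DMF, rt
Reagents that add atoms: tert-butyldimethylsilyl chloride CC(C)(C)[Si](C)(C)Cl
Why: Luche 1,2-reduction should take the unhindered conjugated C2 ketone in preference to the neopentyl C8 ketone and the furyl ketone, and silylation masks the alcohol for the palladium and base steps that follow, the C2 configuration being left uncontrolled because it is reset in steps 17 and 18.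

Step 12
Reactants: 27 C2 tert-butyldimethylsilyl ether
Product: 28 tetracyclic diketone (ring C closed through C1–C16; furyl at C1 and H at C10 both on the bottom face; C8 ketone; C2 silyl ether)
Conditions: Pd(OAc)2 (10 mol%), PPh3 (30 mol%), HCO2Na (2 equiv), Bu4NCl (1 equiv), DMF, 85 °C
Reagents that add atoms: none
Why: In this intramolecular reductive Heck reaction, oxidative addition at the furyl bromide should be followed by 7-endo syn-carbopalladation of C10=C1 (C16 to the less hindered C1, because C10 is flanked by two quaternary carbons) and, as the tertiary C10–Pd bond has no syn β-hydrogen, by formate-derived hydride capture, so that furyl and hydrogen are both delivered from the bottom face on which the C9 tether lies, setting C1 and the trans ring fusion at C10.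

Step 13
Reactants: 28 tetracyclic diketone
Product: 30 C7=C8 enol triflate, via potassium enolate 29 (not isolated)
Conditions: KN(SiMe3)2 (1.1 equiv), THF, −78 °C; then PhNTf2, −78 → 0 °C
Reagents that add atoms: N-phenylbis(trifluoromethanesulfonimide) O=S(=O)(N(c1ccccc1)S(=O)(=O)C(F)(F)F)C(F)(F)F
Why: Kinetic deprotonation should occur at the accessible C7 methylene of the C8 ketone (C9 is quaternary and the 3-furyl ketone is a vinylogous ester with slowly removed neopentyl C11 protons), and O-triflation of the enolate should give the enol triflate without forming a stereocentre.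

Step 14
Reactants: 30 C7=C8 enol triflate
Product: 31 C7=C8 alkene carrying methyl C17 on C8
Conditions: MeZnCl (3 equiv), Pd(PPh3)4 (5 mol%), THF, 50 °C
Reagents that add atoms: methylzinc chloride C[Zn]Cl
Why: Negishi cross-coupling of the alkenyl triflate with MeZnCl should install C17 on C8 while tolerating the ketone, lactone and silyl ether, with no stereocentre formed.

Step 15
Reactants: 31 C7=C8 alkene
Product: 33 C7 alcohol (C7–OH on the bottom face and equatorial; C17 on the top face and equatorial), via alkylborane 32 (not isolated)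
Conditions: BH3·SMe2 (1.5 equiv), THF, 0 °C → rt; then 30% H2O2, aq. NaHCO3, 0 °C
Reagents that add atoms: hydrogen peroxide OO
Why: Hydroboration–oxidation should add boron to the less substituted C7 and hydrogen to C8 in a syn fashion from the bottom face, because the top face of ring B is screened by the axial C19 and C20 groups, and oxidation with retention then gives the trans-diequatorial C7–OH/C17 pair while the vinylogous-ester furyl ketone is reduced only slowly by the limited borane.

Step 16
Reactants: 33 C7 alcohol
Product: 34 C7 acetate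
Conditions: Ac2O, 4-(dimethylamino)pyridine (cat.), pyridine, rt
Reagents that add atoms: acetic anhydride CC(=O)OC(C)=O
Why: Standard nucleophile-catalysed acylation of the only free hydroxyl should give the C7 acetate with retention of configuration.

Step 17
Reactants: 34 C7 acetate
Product: 36 γ-oxo butenolide (C2 ketone), via C2 alcohol 35 (not isolated)
Conditions: Bu4NF, AcOH, THF, rt; aqueous work-up; then Dess–Martin periodinane, NaHCO3, CH2Cl2, rt
Reagents that add atoms: none
Why: Buffered fluoride should cleave the allylic silyl ether without acetate migration, and Dess–Martin oxidation should convert both C2 epimers of alcohol 35 into the single ketone 36 (stereoconvergence), the epimerisable C1 keeping its equatorial furyl group.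

Step 18
Reactants: 36 γ-oxo butenolide
Product: 37 target CNP0182929.2
Conditions: NaBH4, CeCl3·7H2O, MeOH, −78 °C
Reagents that add atoms: none
Why: Luche reduction should attack the activated C2 ketone in a 1,2 sense from the axial bottom direction, giving the equatorial C2 alcohol on the top face trans to the C1 furyl group, while the vinylogous-ester C12 ketone, the acetate and the lactone stay untouched at −78 °C.

## Compound list

1 | pent-1-en-3-one | CCC(=O)C=C | starting material
2 | 1-bromopentan-3-one | CCC(=O)CCBr | intermediate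
3 | 2-(2-bromoethyl)-2-ethyl-1,3-dioxolane | CCC1(CCBr)OCCO1 | intermediate
4 | 1,4-dioxaspiro[4.5]dec-6-en-8-one | O=C1C=CC2(CC1)OCCO2 | starting material
5 | [2-(2-ethyl-1,3-dioxolan-2-yl)ethyl]magnesium bromide | CCC1(CC[Mg]Br)OCCO1 | intermediate
6 | 6-[2-(2-ethyl-1,3-dioxolan-2-yl)ethyl]-8-(trimethylsilyloxy)-1,4-dioxaspiro[4.5]dec-7-ene (racemic) | C[Si](C)(C)OC1=CC(CCC3(CC)OCCO3)C2(CC1)OCCO2 | intermediate
7 | 6-[2-(2-ethyl-1,3-dioxolan-2-yl)ethyl]-1,4-dioxaspiro[4.5]dec-6-en-8-one | O=C1C=C(CCC3(CC)OCCO3)C2(CC1)OCCO2 | intermediate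
8 | 6,7-dibromo-6-[2-(2-ethyl-1,3-dioxolan-2-yl)ethyl]-1,4-dioxaspiro[4.5]decan-8-one (diastereomer mixture) | O=C1C(Br)C(Br)(CCC3(CC)OCCO3)C2(CC1)OCCO2 | intermediate
9 | 7-bromo-6-[2-(2-ethyl-1,3-dioxolan-2-yl)ethyl]-1,4-dioxaspiro[4.5]dec-6-en-8-one | O=C1C(Br)=C(CCC3(CC)OCCO3)C2(CC1)OCCO2 | intermediate
10 | (8R)-7-bromo-6-[2-(2-ethyl-1,3-dioxolan-2-yl)ethyl]-1,4-dioxaspiro[4.5]dec-6-en-8-ol | O[C@@H]1CCC2(OCCO2)C(CCC3(CC)OCCO3)=C1Br | intermediate
11 | (8R)-7-bromo-6-[2-(2-ethyl-1,3-dioxolan-2-yl)ethyl]-8-[(tributylstannyl)methoxy]-1,4-dioxaspiro[4.5]dec-6-ene | CCCC[Sn](CCCC)(CCCC)CO[C@@H]1CCC2(OCCO2)C(CCC3(CC)OCCO3)=C1Br | intermediate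
12 | (8R)-7-bromo-6-[2-(2-ethyl-1,3-dioxolan-2-yl)ethyl]-8-(lithiomethoxy)-1,4-dioxaspiro[4.5]dec-6-ene | [Li]CO[C@@H]1CCC2(OCCO2)C(CCC3(CC)OCCO3)=C1Br | intermediate
13 | lithium [(6S)-7-bromo-6-[2-(2-ethyl-1,3-dioxolan-2-yl)ethyl]-1,4-dioxaspiro[4.5]dec-7-en-6-yl]methoxide | CCC1(OCCO1)CC[C@@]2(CO[Li])C(Br)=CCCC23OCCO3 | intermediate
14 | lithium [(6S)-6-[2-(2-ethyl-1,3-dioxolan-2-yl)ethyl]-7-lithio-1,4-dioxaspiro[4.5]dec-7-en-6-yl]methoxide | CCC1(OCCO1)CC[C@@]2(CO[Li])C([Li])=CCCC23OCCO3 | intermediate
15 | (6S)-6-[2-(2-ethyl-1,3-dioxolan-2-yl)ethyl]-6-(hydroxymethyl)-1,4-dioxaspiro[4.5]dec-7-ene-7-carboxylic acid | CCC1(OCCO1)CC[C@@]2(CO)C(C(=O)O)=CCCC23OCCO3 | intermediate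
16 | (3aS)-3a-[2-(2-ethyl-1,3-dioxolan-2-yl)ethyl]-5,6-dihydro-3H-spiro[2-benzofuran-4,2'-[1,3]dioxolan]-1(3aH)-one | CCC1(OCCO1)CC[C@@]23COC(=O)C2=CCCC34OCCO4 | intermediate
17 | (3aS)-3a-(3-oxopentyl)-5,6-dihydro-2-benzofuran-1,4(3H,3aH)-dione | CCC(=O)CC[C@@]12COC(=O)C1=CCCC2=O | intermediate
18 | tricyclic enone lactone: rings A and B plus the C18/C19 lactone, C8 ketone conjugated to C9(Me)=C10, C3=C4, C5 configured as in 16 | O=C1CC[C@@]23COC(=O)C2=CCCC3=C1C | intermediate
19 | 2-bromofuran-3-carboxylic acid | OC(=O)c1ccoc1Br | starting material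
20 | 2-bromofuran-3-carbonyl chloride | ClC(=O)c1ccoc1Br | intermediate
21 | 1-(2-bromofuran-3-yl)-2-diazoethan-1-one | [N-]=[N+]=CC(=O)c1ccoc1Br | intermediate
22 | 2-bromo-1-(2-bromofuran-3-yl)ethan-1-one | BrCC(=O)c1ccoc1Br | intermediate
23 | potassium dienolate of 18 (O– on C8; C8=C9 and C10=C1) | CC1=C([O-])CC[C@@]23COC(=O)C2=CCC=C13.[K+] | intermediate
24 | C9-alkylated diketone: C9 carries C20 (top) and CH2C(=O)(2-bromofuran-3-yl) (bottom); C8 ketone; C10=C1 and C3=C4; lactone | Brc1occc1C(=O)C[C@@]2(C)C(=O)CC[C@@]34COC(=O)C3=CCC=C24 | intermediate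
25 | cross-conjugated dienone: as 24 with a C2 ketone | Brc1occc1C(=O)C[C@@]2(C)C(=O)CC[C@@]34COC(=O)C3=CC(=O)C=C24 | intermediate
26 | bis-allylic C2 alcohol (C2 epimer mixture) | Brc1occc1C(=O)C[C@@]2(C)C(=O)CC[C@@]34COC(=O)C3=CC(O)C=C24 | intermediate
27 | C2 tert-butyldimethylsilyl ether of 26 (C2 epimer mixture) | Brc1occc1C(=O)C[C@@]2(C)C(=O)CC[C@@]34COC(=O)C3=CC(O[Si](C)(C)C(C)(C)C)C=C24 | intermediate
28 | tetracyclic diketone: ring C closed (C1–C16), furyl at C1 and H-10 on the bottom face, C8 ketone, C2 silyl ether (C2 epimer mixture) | O=C1CC[C@@]23COC(=O)C2=CC(O[Si](C)(C)C(C)(C)C)[C@H]2c4occc4C(=O)C[C@]1(C)[C@@H]23 | intermediate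
29 | potassium C7=C8 enolate of 28 | [K+].[O-]C1=CC[C@@]23COC(=O)C2=CC(O[Si](C)(C)C(C)(C)C)[C@H]2c4occc4C(=O)C[C@]1(C)[C@@H]23 | intermediate
30 | C7=C8 enol triflate (triflate on C8) | FC(F)(F)S(=O)(=O)OC1=CC[C@@]23COC(=O)C2=CC(O[Si](C)(C)C(C)(C)C)[C@H]2c4occc4C(=O)C[C@]1(C)[C@@H]23 | intermediate
31 | C7=C8 alkene with methyl C17 on C8 | CC1=CC[C@@]23COC(=O)C2=CC(O[Si](C)(C)C(C)(C)C)[C@H]2c4occc4C(=O)C[C@]1(C)[C@@H]23 | intermediate
32 | C7 alkylborane (BH2 on the bottom face; H-8 on the bottom face) | B[C@H]1C[C@@]23COC(=O)C2=CC(O[Si](C)(C)C(C)(C)C)[C@H]2c4occc4C(=O)C[C@@](C)([C@@H]1C)[C@@H]23 | intermediate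
33 | C7 alcohol (OH bottom, C17 top; C2 silyl ether, C2 epimer mixture) | O[C@H]1C[C@@]23COC(=O)C2=CC(O[Si](C)(C)C(C)(C)C)[C@H]2c4occc4C(=O)C[C@@](C)([C@@H]1C)[C@@H]23 | intermediate
34 | C7 acetate of 33 | CC(=O)O[C@H]1C[C@@]23COC(=O)C2=CC(O[Si](C)(C)C(C)(C)C)[C@H]2c4occc4C(=O)C[C@@](C)([C@@H]1C)[C@@H]23 | intermediate
35 | C2 alcohol of the C7 acetate (C2 epimer mixture) | CC(=O)O[C@H]1C[C@@]23COC(=O)C2=CC(O)[C@H]2c4occc4C(=O)C[C@@](C)([C@@H]1C)[C@@H]23 | intermediate
36 | γ-oxo butenolide: C2 ketone, all other centres as in the target | CC(=O)O[C@H]1C[C@@]23COC(=O)C2=CC(=O)[C@H]2c4occc4C(=O)C[C@@](C)([C@@H]1C)[C@@H]23 | intermediate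
37 | CNP0182929.2: C7 acetate, C2 alcohol (top face), C12 ketone, furan fused to ring C, C18/C19 lactone | CC(=O)O[C@H]1C[C@@]23COC(=O)C2=C[C@H](O)[C@H]2c4occc4C(=O)C[C@@](C)([C@@H]1C)[C@@H]23 | target

## Count and risks

Total step count: 18. Longest linear sequence: 17 steps (steps 1 to 7 and 9 to 18; step 8 prepares the furan fragment).

Steps most likely to fail:

1. Step 12. The aryl–palladium species may be reduced by formate before it inserts (hydrodebromination), or may insert 6-exo at C10 instead of 7-endo at C1 across the hindered trisubstituted alkene. Fallback, from 27 and returning at 28: a tin-hydride radical cyclisation (Bu3SnH added slowly, AIBN, benzene, 80 °C). The furyl radical should add 7-endo to the less substituted C1, and the tertiary C10 radical should take hydrogen from Bu3SnH on the open bottom face. This makes no new compound (F0).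

2. Step 6. The vinyllithium stage may be lost by protonation, bromine–lithium exchange may begin before the sigmatropic shift is complete, or a [1,2] shift may compete at the hindered C5 terminus. Fallback, from 11 and returning at 16: n-BuLi alone (THF, −78 °C) stops at the Still rearrangement, and the bromo homoallylic alcohol [(6S)-7-bromo-6-[2-(2-ethyl-1,3-dioxolan-2-yl)ethyl]-1,4-dioxaspiro[4.5]dec-7-en-6-yl]methanol F1 is isolated. Carbonylative lactonisation of this alkenyl bromide with zerovalent palladium (Pd(PPh3)4, CO at 1 atm, Et3N, MeCN, 70 °C) then forms C18–C4 and the lactone.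

3. Step 9. The bromomethyl ketone may be destroyed by the basic dienolate (proton transfer, attack at its carbonyl), or O-alkylation may compete at the hindered C9. Fallback, from 18 and returning at 24: Me3SiOTf and Et3N give the heteroannular silyl dienol ether F2. Rh2(OAc)4-catalysed decomposition of diazoketone 21 (from step 8) should cyclopropanate the electron-rich C8=C9 enol ether bond from the bottom face, giving siloxycyclopropane F3. Bu4NF with AcOH then opens the C8–C11 bond to the 1,4-diketone 24.

Further compounds

F0 | step 12 | none | none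
F1 | step 6 | [(6S)-7-bromo-6-[2-(2-ethyl-1,3-dioxolan-2-yl)ethyl]-1,4-dioxaspiro[4.5]dec-7-en-6-yl]methanol | CCC1(OCCO1)CC[C@@]2(CO)C(Br)=CCCC23OCCO3
F2 | step 9 | trimethylsilyl dienol ether of 18 (Me3SiO on C8; C8=C9 and C10=C1) | CC1=C(O[Si](C)(C)C)CC[C@@]23COC(=O)C2=CCC=C13
F3 | step 9 | siloxycyclopropane (C8, C9, C11 ring; Me3SiO on C8 top, C11 bottom carrying the 2-bromo-3-furoyl group; C11 configuration unassigned) | Brc1occc1C(=O)C5[C@@]2(C)[C@]5(O[Si](C)(C)C)CC[C@@]34COC(=O)C3=CCC=C24
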